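**Plan**

1. Numbering (elemane): the carbocycle is C5–C6–C7–C8–C9–C10. C10 carries CH3 and the C1=C2 enol acetate, C5 the C4(=C3)C15 isopropenyl group, C6–O and C7–C11(=C13)–C12 form the lactone, C8 carries the angelate and C9 the acetate. β is the face of the 10-CH3 group; the target is 5S,6R,7S,8R,9R,10S.
2. Retrosynthesis: the esters on O8 and O9 and C15 (isopropenyl ← methyl ketone ← vinyl) are removed and the lactone C12–O6 is opened. The carbocycle is then cut in one stroke at C5–C6 and C9–C10 into a C6–C9 dialdehyde (8) and a C3–C4–C5–C10–C1–C2 triene (12).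
3. Enabling feature: the ring is a cyclohexane-1,4-diol (O on C6 and C9) whose intervening carbons C10 (quaternary) and C5 (alkenyl-bearing) are vicinal. This is the retron of two consecutive carbonyl allylborations by one diene-derived 1,2-bis(boronate): C10 adds to C9=O, then C5 adds to C6=O.
4. Forward order: fragment A (8) comes from itaconic anhydride and ethyl glyoxylate by an auxiliary-controlled aldol; fragment B (13) comes from (Z)-3-methylpent-2-en-4-yn-1-ol. Their union builds the only carbocycle; the lactone ring follows, then the acetate, C15 and the angelate.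
5. Stereochemistry: C7/C8 come from the thiazolidinethione syn aldol. One C–B stereocentre is set by catalytic enantioselective diboration, and C9, C10, C5 and C6 are all relayed from it in the key step through chair transition states. The Z enol acetate comes from the bought Z-enynol and a Z-selective ruthenium-catalysed addition of acetic acid; the angelate geometry is bought.

Key step: step 10

Assumption: the (S,S) enantiomer of the TADDOL-derived phosphonite ligand is taken to give the 5S configuration of 13; if the sense of induction is the opposite, the (R,R) ligand is used.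
Remark: dialdehyde 8 is configurationally labile at C7 and is used crude, directly after its preparation.

**Route**

Step 1
Reactants: 1 (4R)-4-benzyl-1,3-thiazolidine-2-thione; 2 itaconic anhydride
Product: 3 4-[(4R)-4-benzyl-2-sulfanylidene-1,3-thiazolidin-3-yl]-2-methylidene-4-oxobutanoic acid
Conditions: NaN(SiMe3)2, THF, −78 °C; then 2, −78 → −20 °C; aq. HCl work-up
Reagents that add atoms: none
Why: N-acylation by anhydride ring opening: the sodium salt of 1 should attack the non-conjugated, less hindered carbonyl of 2 (the one next to CH2, as in the known aminolysis and alcoholysis of itaconic anhydride), which puts the auxiliary on C6 and leaves the C12 acrylic acid free.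

Step 2
Reactants: 3 the acid from step 1
Product: 4 tert-butyl 4-[(4R)-4-benzyl-2-sulfanylidene-1,3-thiazolidin-3-yl]-2-methylidene-4-oxobutanoate
Conditions: Cl3CC(=NH)OtBu, BF3·OEt2 (cat.), CH2Cl2/cyclohexane, rt
Reagents that add atoms: tert-butyl 2,2,2-trichloroacetimidate, CC(C)(C)OC(=N)C(Cl)(Cl)Cl
Why: Acid-catalysed O-alkylation of the carboxylic acid by the imidate (tert-butyl ester formation) under non-basic conditions that should not isomerise the β,γ-unsaturated acyl unit; the tert-butyl ester is chosen because it resists iBu2AlH in step 5.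

Step 3
Reactants: 4 the tert-butyl ester; 5 ethyl glyoxylate
Product: 6 5-tert-butyl 1-ethyl (2R,3R)-3-{[(4R)-4-benzyl-2-sulfanylidene-1,3-thiazolidin-3-yl]carbonyl}-2-hydroxy-4-methylidenepentanedioate
Conditions: TiCl4, iPr2NEt, N-methylpyrrolidinone, CH2Cl2, −78 → 0 °C; then 5 (freshly distilled), −78 °C
Reagents that add atoms: none
Why: Titanium enolate aldol of an N-acyl thiazolidinethione (Evans-syn sense): the Z-enolate should add through its α-carbon C7 in a closed chair transition state on the face away from the benzyl group, which sets C7 and C8 together as the 2R,3R syn adduct.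

Step 4
Reactants: 6 the aldol adduct
Product: 7 5-tert-butyl 1-ethyl (2R,3R)-3-{[(4R)-4-benzyl-2-sulfanylidene-1,3-thiazolidin-3-yl]carbonyl}-2-[(tert-butyldimethylsilyl)oxy]-4-methylidenepentanedioate
Conditions: TBSOTf, 2,6-lutidine, CH2Cl2, −78 → 0 °C
Reagents that add atoms: tert-butyldimethylsilyl trifluoromethanesulfonate, CC(C)(C)[Si](C)(C)OS(=O)(=O)C(F)(F)F
Why: Silylation of the secondary alcohol with the silyl triflate, done promptly because the free β-hydroxy thioimide can undergo retro-aldol cleavage; the silyl ether later blocks O8 so that only O6 can lactonise.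

Step 5
Reactants: 7 the silyl ether
Product: 8 tert-butyl (3R,4R)-4-[(tert-butyldimethylsilyl)oxy]-3-formyl-2-methylidene-5-oxopentanoate (C6 = formyl carbon, C9 = C5 of the pentanoate)
Conditions: iBu2AlH (2.3 equiv), CH2Cl2, −78 °C; MeOH, aq. Rochelle salt, 0 °C; used crude
Reagents that add atoms: none
Why: Partial reduction with iBu2AlH: the N-acyl thiazolidinethione and the α-silyloxy ethyl ester should each give a tetrahedral aluminium intermediate that is stable at −78 °C and releases the aldehyde on work-up, while the hindered conjugated tert-butyl ester should not react.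

Step 6
Reactants: 9 (2Z)-3-methylpent-2-en-4-yn-1-ol
Product: 10 (2Z)-3-methylpent-2-en-4-ynal
Conditions: MnO2 (activated), CH2Cl2, rt
Reagents that add atoms: none
Why: MnO2 oxidation of the allylic alcohol to the enal under neutral conditions, which should keep the Z geometry of the trisubstituted alkene.

Step 7
Reactants: 10 the enynal
Product: 11 (3Z)-4-methylhexa-1,3-dien-5-yne
Conditions: Ph3PCH3Br, KOtBu, Et2O, 0 °C → rt; kept as a solution (volatile)
Reagents that add atoms: methyltriphenylphosphonium bromide, C[P+](c1ccccc1)(c1ccccc1)c1ccccc1.[Br-]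
Why: Wittig methylenation of the non-enolisable enal should give the terminal vinyl group (C4=C3) without touching the Z alkene or the alkyne.

Step 8
Reactants: 11 the dienyne
Product: 12 (1Z,3Z)-3-methylhexa-1,3,5-trien-1-yl acetate
Conditions: Ru(η3-CH2C(CH3)CH2)2(Ph2P(CH2)4PPh2) (2 mol %), AcOH (1.2 equiv), toluene, 50 °C
Reagents that add atoms: acetic acid, CC(=O)O
Why: Ruthenium-vinylidene-mediated anti-Markovnikov addition of a carboxylic acid to a terminal alkyne, a reaction type known for conjugated enynes: acetate attacks the vinylidene carbon and protonolysis should deliver the Z enol ester, so the Z C1=C2 enol acetate is set here.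

Step 9
Reactants: 12 the trienyl acetate
Product: 13 (1Z,3Z,5S)-3-methyl-5,6-bis(4,4,5,5-tetramethyl-1,3,2-dioxaborolan-2-yl)hexa-1,3-dien-1-yl acetate
Conditions: Pt(dba)3 (3 mol %), (S,S)-TADDOL-derived phenylphosphonite with 3,5-diisopropylphenyl groups (6 mol %), B2pin2, THF, 60 °C
Reagents that add atoms: bis(pinacolato)diboron, CC1(C)OB(B2OC(C)(C)C(C)(C)O2)OC1(C)C
Why: Platinum-catalysed enantioselective 1,2-diboration of the terminal alkene of a 1,3-diene: the Z-disposed substituent on C10 keeps the diene out of the s-cis conformation, so 1,2- rather than 1,4-addition is expected (as known for cis- and 4,4-disubstituted dienes), the internal trisubstituted and enol ester alkenes should be left, and the chiral phosphonite sets the C–B stereocentre (5S).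

Step 10
Reactants: 13 the 1,2-bis(boronate); 8 the dialdehyde
Product: 16 cyclohexanediol tert-butyl ester, via E-allylboronate aldehyde 14 (not isolated), via bis(O-boronate) 15 (not isolated)
Conditions: toluene, 4 Å molecular sieves, 23 → 50 °C; then pH 7 buffer/aq. NaHCO3
Reagents that add atoms: none
Why: The secondary allylic boronate of 13 adds through its γ-carbon C10 to the inductively activated α-silyloxy aldehyde C9 of 8 in a closed six-membered chair (syn SE2'), which moves the double bond to C4=C5 and turns the spectator primary boronate into a new E-allylboronate (14); this adds intramolecularly through C5 to the C6 aldehyde and closes the cyclohexane, leaving the C4=C3 vinyl group on C5. The closest precedent is the tandem 1,2-diboration/double allylation of 1,3-dienes with 1,4-dicarbonyl compounds to give cyclohexane-1,4-diols. The single ring closure is a 6-exo-trig carbonyl allylboration through a trans-decalin-like chair–chair transition state in which the substituents on C7, C8 and C9 and the forming bonds at C5 and C6 are all equatorial. C10 and C9 are set by the C–B stereocentre of 13 together with the Z-diene geometry (CH2Bpin equatorial, acetoxyvinyl axial on the γ-carbon, aldehyde chain equatorial: 9R,10S); C5 and C6 are set by the E geometry of 14 and the all-equatorial chair, that is, relayed from C9/C10 and C7/C8 (5S,6R). The step needs C9 to react before C6 (secured by the α-oxygen activation of C9 and the greater hindrance at C6), an E-allylboronate in 14 (secured because an axial CH2Bpin would clash 1,3-diaxially with the Z substituent on C10), and reagent control over the Felkin–Anh preference of the α-silyloxy aldehyde (secured by the same conformational lock of the α-substituted allylboronate).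

Step 11
Reactants: 16 the cyclohexanediol tert-butyl ester
Product: 18 lactone alcohol, via hydroxy acid 17 (not isolated)
Conditions: CF3CO2H, CH2Cl2, 0 °C, brief
Reagents that add atoms: none
Why: Acidolysis of the tert-butyl ester followed by acid-catalysed lactonisation (5-exo-trig acyl substitution) of the 6α-hydroxyl onto C12 should give the trans-fused α-methylene γ-lactone; O8 is silylated and the 9-hydroxyl would need a bridged δ-lactone, so only O6 can close.

Step 12
Reactants: 18 the lactone alcohol
Product: 19 (1Z)-2,9β-diacetoxy-8α-[(tert-butyldimethylsilyl)oxy]-15-norelema-1,3,11(13)-trien-12,6α-olide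
Conditions: Ac2O, pyridine, DMAP (cat.), CH2Cl2, 0 °C → rt
Reagents that add atoms: acetic anhydride, CC(=O)OC(C)=O
Why: DMAP-catalysed acetylation of the hindered equatorial 9β-hydroxyl, the only free hydroxyl group.

Step 13
Reactants: 19 the diacetate
Product: 20 (1Z)-2,9β-diacetoxy-8α-[(tert-butyldimethylsilyl)oxy]-4-oxo-15-norelema-1,11(13)-dien-12,6α-olide
Conditions: Pd(Quinox)Cl2 (5 mol %; Quinox = 2-(4,5-dihydrooxazol-2-yl)quinoline), AgSbF6 (12 mol %), aq. tBuOOH, CH2Cl2, 0 °C → rt
Reagents that add atoms: tert-butyl hydroperoxide, CC(C)(C)OO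
Why: Peroxide-mediated Wacker-type oxidation (Tsuji–Wacker reaction): the only monosubstituted alkene should undergo Markovnikov oxypalladation to the methyl ketone, the quinoline–oxazoline ligand enforcing ketone selectivity, while the conjugated 1,1-disubstituted methylene and the hindered 1,2-disubstituted enol acetate are much less reactive; C5 stays equatorial.

Step 14
Reactants: 20 the methyl ketone
Product: 21 (1Z)-2,9β-diacetoxy-8α-[(tert-butyldimethylsilyl)oxy]elema-1,3,11(13)-trien-12,6α-olide
Conditions: Zn, CH2Br2, TiCl4, THF (pre-formed reagent); then 20, CH2Cl2, 0 °C → rt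
Reagents that add atoms: dibromomethane, BrCBr
Why: Lombardo methylenation: the non-basic zinc–titanium methylene reagent should convert the ketone into the isopropenyl group without enolisation at C5, β-elimination of the lactone oxygen or attack on the lactone and acetate carbonyls.

Step 15
Reactants: 21 the silyl ether
Product: 22 (1Z)-2,9β-diacetoxy-8α-hydroxyelema-1,3,11(13)-trien-12,6α-olide
Conditions: HF·pyridine, pyridine, THF, 0 °C → rt
Reagents that add atoms: none
Why: Si–O cleavage by buffered HF·pyridine, mildly acidic conditions under which the acetate, the enol acetate and the α-methylene lactone should survive and 9→8 acetyl migration should be slow.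

Step 16
Reactants: 22 the 8α-alcohol; 23 angelic acid
Product: 24 (1Z)-2,9β-diacetoxy-8α-[(Z)-2-methylbut-2-enoyloxy]elema-1,3,11(13)-trien-12,6α-olide (target, 5S,6R,7S,8R,9R,10S)
Conditions: 23, 2,4,6-Cl3C6H2COCl, Et3N, toluene, rt; then 22, 80 °C
Reagents that add atoms: none
Why: Yamaguchi esterification through the mixed 2,4,6-trichlorobenzoic anhydride without DMAP, conditions known to acylate hindered secondary alcohols with angelic acid without Z→E isomerisation to the tiglate.

**Compound list**

1 | (4R)-4-benzyl-1,3-thiazolidine-2-thione | S=C1N[C@H](Cc2ccccc2)CS1 | starting material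
2 | itaconic anhydride | C=C1CC(=O)OC1=O | starting material
3 | 4-[(4R)-4-benzyl-2-sulfanylidene-1,3-thiazolidin-3-yl]-2-methylidene-4-oxobutanoic acid | C=C(CC(=O)N1[C@H](Cc2ccccc2)CSC1=S)C(=O)O | intermediate
4 | tert-butyl 4-[(4R)-4-benzyl-2-sulfanylidene-1,3-thiazolidin-3-yl]-2-methylidene-4-oxobutanoate | C=C(CC(=O)N1[C@H](Cc2ccccc2)CSC1=S)C(=O)OC(C)(C)C | intermediate
5 | ethyl glyoxylate | CCOC(=O)C=O | starting material
6 | 5-tert-butyl 1-ethyl (2R,3R)-3-{[(4R)-4-benzyl-2-sulfanylidene-1,3-thiazolidin-3-yl]carbonyl}-2-hydroxy-4-methylidenepentanedioate | CCOC(=O)[C@H](O)[C@@H](C(=C)C(=O)OC(C)(C)C)C(=O)N1[C@H](Cc2ccccc2)CSC1=S | intermediate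
7 | 5-tert-butyl 1-ethyl (2R,3R)-3-{[(4R)-4-benzyl-2-sulfanylidene-1,3-thiazolidin-3-yl]carbonyl}-2-[(tert-butyldimethylsilyl)oxy]-4-methylidenepentanedioate | CCOC(=O)[C@H](O[Si](C)(C)C(C)(C)C)[C@@H](C(=C)C(=O)OC(C)(C)C)C(=O)N1[C@H](Cc2ccccc2)CSC1=S | intermediate
8 | tert-butyl (3R,4R)-4-[(tert-butyldimethylsilyl)oxy]-3-formyl-2-methylidene-5-oxopentanoate | O=C[C@H](O[Si](C)(C)C(C)(C)C)[C@H](C=O)C(=C)C(=O)OC(C)(C)C | intermediate
9 | (2Z)-3-methylpent-2-en-4-yn-1-ol | C#C/C(C)=C\CO | starting material
10 | (2Z)-3-methylpent-2-en-4-ynal | C#C/C(C)=C\C=O | intermediate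
11 | (3Z)-4-methylhexa-1,3-dien-5-yne | C#C/C(C)=C\C=C | intermediate
12 | (1Z,3Z)-3-methylhexa-1,3,5-trien-1-yl acetate | CC(=O)O/C=C\C(C)=C/C=C | intermediate
13 | (1Z,3Z,5S)-3-methyl-5,6-bis(4,4,5,5-tetramethyl-1,3,2-dioxaborolan-2-yl)hexa-1,3-dien-1-yl acetate | CC(=O)O/C=C\C(C)=C/[C@H](CB1OC(C)(C)C(C)(C)O1)B1OC(C)(C)C(C)(C)O1 | intermediate
14 | open-chain adduct after the first allylation: C6 aldehyde, C7 tert-butyl acrylate, 8-OTBS, 9-O-Bpin, C10 bearing CH3, (Z)-2-acetoxyvinyl and (E)-3-(pinacolboryl)prop-1-enyl; C7–C10 configured as in 24 | O=C[C@H](C(=C)C(=O)OC(C)(C)C)[C@@H](O[Si](C)(C)C(C)(C)C)[C@H](OB1OC(C)(C)C(C)(C)O1)[C@@](C)(/C=C\OC(C)=O)/C=C/CB1OC(C)(C)C(C)(C)O1 | intermediate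
15 | 6α,9β-bis(O-pinacolboryl) derivative of 16 | CC1(C)OB(O[C@H]2[C@H](C(=C)C(=O)OC(C)(C)C)[C@@H](O[Si](C)(C)C(C)(C)C)[C@H](OB3OC(C)(C)C(C)(C)O3)[C@@](C)(/C=C\OC(C)=O)[C@@H]2C=C)OC1(C)C | intermediate
16 | tert-butyl (1Z)-2-acetoxy-8α-[(tert-butyldimethylsilyl)oxy]-6α,9β-dihydroxy-15-norelema-1,3,11(13)-trien-12-oate (cyclohexane with 10β-CH3, 10α-(Z)-2-acetoxyvinyl, 5β-vinyl, 6α-OH, 7β-acrylate, 8α-OTBS, 9β-OH) | O[C@H]1[C@H](C(=C)C(=O)OC(C)(C)C)[C@@H](O[Si](C)(C)C(C)(C)C)[C@H](O)[C@@](C)(/C=C\OC(C)=O)[C@@H]1C=C | intermediate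
17 | (1Z)-2-acetoxy-8α-[(tert-butyldimethylsilyl)oxy]-6α,9β-dihydroxy-15-norelema-1,3,11(13)-trien-12-oic acid | O[C@H]1[C@H](C(=C)C(=O)O)[C@@H](O[Si](C)(C)C(C)(C)C)[C@H](O)[C@@](C)(/C=C\OC(C)=O)[C@@H]1C=C | intermediate
18 | (1Z)-2-acetoxy-8α-[(tert-butyldimethylsilyl)oxy]-9β-hydroxy-15-norelema-1,3,11(13)-trien-12,6α-olide | C=C1C(=O)O[C@H]2[C@H]1[C@@H](O[Si](C)(C)C(C)(C)C)[C@H](O)[C@@](C)(/C=C\OC(C)=O)[C@@H]2C=C | intermediate
19 | (1Z)-2,9β-diacetoxy-8α-[(tert-butyldimethylsilyl)oxy]-15-norelema-1,3,11(13)-trien-12,6α-olide | C=C1C(=O)O[C@H]2[C@H]1[C@@H](O[Si](C)(C)C(C)(C)C)[C@H](OC(C)=O)[C@@](C)(/C=C\OC(C)=O)[C@@H]2C=C | intermediate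
20 | (1Z)-2,9β-diacetoxy-8α-[(tert-butyldimethylsilyl)oxy]-4-oxo-15-norelema-1,11(13)-dien-12,6α-olide | C=C1C(=O)O[C@H]2[C@H]1[C@@H](O[Si](C)(C)C(C)(C)C)[C@H](OC(C)=O)[C@@](C)(/C=C\OC(C)=O)[C@@H]2C(C)=O | intermediate
21 | (1Z)-2,9β-diacetoxy-8α-[(tert-butyldimethylsilyl)oxy]elema-1,3,11(13)-trien-12,6α-olide | C=C1C(=O)O[C@H]2[C@H]1[C@@H](O[Si](C)(C)C(C)(C)C)[C@H](OC(C)=O)[C@@](C)(/C=C\OC(C)=O)[C@@H]2C(=C)C | intermediate
22 | (1Z)-2,9β-diacetoxy-8α-hydroxyelema-1,3,11(13)-trien-12,6α-olide | C=C1C(=O)O[C@H]2[C@H]1[C@@H](O)[C@H](OC(C)=O)[C@@](C)(/C=C\OC(C)=O)[C@@H]2C(=C)C | intermediate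
23 | angelic acid, (2Z)-2-methylbut-2-enoic acid | C/C=C(/C)C(=O)O | starting material
24 | (1Z)-2,9β-diacetoxy-8α-[(Z)-2-methylbut-2-enoyloxy]elema-1,3,11(13)-trien-12,6α-olide (5S,6R,7S,8R,9R,10S) | C=C1C(=O)O[C@H]2[C@H]1[C@@H](OC(=O)/C(C)=C\C)[C@H](OC(C)=O)[C@@](C)(/C=C\OC(C)=O)[C@@H]2C(=C)C | target

**Step count and risks**

Total step count: 16. Longest linear sequence: 12 steps (steps 1–5, then 10–16); the second branch (steps 6–9) joins at step 10.

The three steps judged most likely to fail:

(a) Key step, step 10. The intermolecular allylboration may not discriminate well enough between the C9 and C6 aldehydes, which would give the regioisomeric ring. The inherent Felkin–Anh preference of the α-silyloxy aldehyde opposes the reagent here and may erode the facial selectivity at C9. C7 may also epimerise while the slow first addition proceeds. The fallback separates the two carbonyl additions; it sets out from 7 and comes back at 16. Reduction of the thioimide of 7 alone (iBu2AlH, 1.05 equiv, −78 °C) should give the aldehyde ester F1. Acetalisation (HC(OMe)3, pyridinium p-toluenesulfonate, MeOH) masks C6 as the dimethyl acetal F2. A second iBu2AlH reduction of the ethyl ester gives the mono-aldehyde F3, in which only C9 can react. Allylboration of F3 with 13 gives the open-chain O-boronate F4 (not isolated). Mild acetal hydrolysis (wet acetone, Amberlyst-15) then frees the C6 aldehyde in F5, which should cyclise at once to the O-boronate F6; aqueous work-up gives 16.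

(b) Step 5. The α-silyloxy ester may be over-reduced to the alcohol or left partly unreduced, and the β,γ-unsaturated aldehyde may epimerise at C7 or suffer double-bond migration during the aqueous aluminium work-up. The fallback is a redox detour under neutral final conditions; it sets out from 7 and comes back at 8. LiBH4 (THF, 0 °C) reduces both acyl groups of 7 to the diol F7 while the tert-butyl ester is left. A buffered double Dess–Martin oxidation (NaHCO3, CH2Cl2) then gives 8 without aqueous base or aluminium salts, and it is used directly.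

(c) Step 13. Hydroxypalladation may occur at the terminal carbon (aldehyde instead of methyl ketone), palladium may cleave or isomerise the enol acetate, or the exocyclic double bond of the lactone may migrate. The fallback replaces oxypalladation by a radical Markovnikov hydration; it sets out from 19 and comes back at 20. Mukaiyama hydration of 19 (Co(acac)2, PhSiH3, O2, iPrOH) should give the secondary alcohol F8 as a mixture of C4 epimers, and Dess–Martin oxidation gives 20.

Further compounds
F1 | step 10 | 5-tert-butyl 1-ethyl (2R,3R)-2-[(tert-butyldimethylsilyl)oxy]-3-formyl-4-methylidenepentanedioate | CCOC(=O)[C@H](O[Si](C)(C)C(C)(C)C)[C@H](C=O)C(=C)C(=O)OC(C)(C)C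
F2 | step 10 | 5-tert-butyl 1-ethyl (2R,3R)-2-[(tert-butyldimethylsilyl)oxy]-3-(dimethoxymethyl)-4-methylidenepentanedioate | CCOC(=O)[C@H](O[Si](C)(C)C(C)(C)C)[C@H](C(OC)OC)C(=C)C(=O)OC(C)(C)C
F3 | step 10 | tert-butyl (3R,4R)-4-[(tert-butyldimethylsilyl)oxy]-3-(dimethoxymethyl)-2-methylidene-5-oxopentanoate | O=C[C@H](O[Si](C)(C)C(C)(C)C)[C@H](C(OC)OC)C(=C)C(=O)OC(C)(C)C
F4 | step 10 | C6 dimethyl acetal of 14 (open-chain 9-O-Bpin adduct with the E-allylboronate) | COC(OC)[C@H](C(=C)C(=O)OC(C)(C)C)[C@@H](O[Si](C)(C)C(C)(C)C)[C@H](OB1OC(C)(C)C(C)(C)O1)[C@@](C)(/C=C\OC(C)=O)/C=C/CB1OC(C)(C)C(C)(C)O1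
F5 | step 10 | 9-hydroxy analogue of 14 (C6 aldehyde, free 9-OH, E-allylboronate) | O=C[C@H](C(=C)C(=O)OC(C)(C)C)[C@@H](O[Si](C)(C)C(C)(C)C)[C@H](O)[C@@](C)(/C=C\OC(C)=O)/C=C/CB1OC(C)(C)C(C)(C)O1
F6 | step 10 | 6α-O-pinacolboryl derivative of 16 (free 9β-OH) | CC1(C)OB(O[C@H]2[C@H](C(=C)C(=O)OC(C)(C)C)[C@@H](O[Si](C)(C)C(C)(C)C)[C@H](O)[C@@](C)(/C=C\OC(C)=O)[C@@H]2C=C)OC1(C)C
F7 | step 5 | tert-butyl (3S,4R)-4-[(tert-butyldimethylsilyl)oxy]-5-hydroxy-3-(hydroxymethyl)-2-methylidenepentanoate | OC[C@H](O[Si](C)(C)C(C)(C)C)[C@H](CO)C(=C)C(=O)OC(C)(C)C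
F8 | step 13 | (1Z)-2,9β-diacetoxy-8α-[(tert-butyldimethylsilyl)oxy]-4-hydroxy-15-norelema-1,11(13)-dien-12,6α-olide (C4 epimers) | C=C1C(=O)O[C@H]2[C@H]1[C@@H](O[Si](C)(C)C(C)(C)C)[C@H](OC(C)=O)[C@@](C)(/C=C\OC(C)=O)[C@@H]2C(C)O
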